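**Retrosynthetic overview**

1. C13–C14 bond and the C14 stereocentre: asymmetric Nozaki–Hiyama–Kishi addition of a C13 alkenyl bromide to acetoxyacetaldehyde, with acetylation in the same pot.
2. C7=C8–CH3: C8 ketone → Δ7 enol triflate → methyl cuprate coupling.
3. Ring B and the C9–C10 bond: one-carbon ring expansion (β-oxido carbenoid 1,2-shift of C10) of a trans-hydrindan-1-one; the carbenoid from 2,5,5-tribromopent-1-ene brings C9 with C11–C13 and C16.
4. Ring A: ring-closing metathesis and hydrogenation of a trans-2-allyl-2-methyl-3-(1,1-dimethylallyl)cyclopentanone, made by enantioselective conjugate prenylation and allylation of 2-methylcyclopent-2-enone.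
5. Ring order: purchased five-membered ring (the future ring B) → ring A → ring B enlarged from five to six members.

Assumption: the SMILES is read as (14S)-labda-7,13(16)-diene-14,15-diyl diacetate with the normal labdane core (5S,9S,10S; trans-decalin, side chain equatorial); labdane numbering (C1–C20) is used in the comments.

**Route**

Step 1
Reactants: 1 1-chloro-3-methylbut-2-ene
Product: 3 trimethyl(3-methylbut-2-en-1-yl)silane, via prenylmagnesium chloride 2 (not isolated)
Conditions: Mg, Me3SiCl, THF, 0 °C → rt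
Reagents that add atoms: chlorotrimethylsilane, C[Si](C)(C)Cl
Why: Barbier-type Grignard silylation; the allylic Grignard is silylated at its unhindered primary terminus.

Step 2
Reactants: 4 2-methylcyclopent-2-en-1-one; 3 trimethyl(3-methylbut-2-en-1-yl)silane; 5 3-iodoprop-1-ene
Product: 8 (2S,3S)-2-methyl-3-(2-methylbut-3-en-2-yl)-2-(prop-2-en-1-yl)cyclopentan-1-one, via silyl enol ether 6 (not isolated), via lithium enolate 7 (not isolated)
Conditions: chiral imidodiphosphorimidate acid HN[P(=NSO2CF3)(O2Ar*)]2 (O2Ar* = 3,3′-diaryl-1,1′-binaphthalene-2,2′-diolate; 2 mol %, enantiomer selected for 3S), toluene, −60 °C; then MeLi, THF, 0 °C; then 5, DMPU, −78 → 0 °C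
Reagents that add atoms: none
Why: Proposed new method: the acid is silylated in situ by 3, the chiral silylium ion pair O-silylates the enone, and 3 attacks C3 through its γ-carbon in an open transition state inside the confined anion pocket (sets 3S and the quaternary C4 of the labdane), after which the β-silyl cation returns Me3Si+ to the counteranion and leaves the regiodefined enol ether 6; the closest known reactions are silylium imidodiphosphorimidate-catalysed Hosomi–Sakurai allylation of aldehydes and Mukaiyama–Michael additions, and the racemic Lewis-acid conjugate Sakurai prenylation of cycloalkenones; MeLi then frees enolate 7, which is allylated anti to the bulky C3 group (sets the 2S quaternary centre, trans).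

Step 3
Reactants: 8 (2S,3S)-2-methyl-3-(2-methylbut-3-en-2-yl)-2-(prop-2-en-1-yl)cyclopentan-1-one
Product: 10 (3aS,7aS)-4,4,7a-trimethyloctahydro-1H-inden-1-one, via hydrindenone 9 (not isolated)
Conditions: RuCl2(=CHPh)(PCy3)(H2IMes) (second-generation Grubbs catalyst, 2 mol %), CH2Cl2, 40 °C; then Pd/C, H2 (1 atm), EtOAc, rt
Reagents that add atoms: none
Why: Ring-closing metathesis of the trans-disposed allyl and vinyl groups closes ring A as a trans-fused cyclohexene (gem-dimethyl assistance), and hydrogenation saturates it; no new stereocentre is formed.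

Step 4
Reactants: 11 (E)-N-tert-butylethanimine; 12 2,3-dibromoprop-1-ene
Product: 15 4-bromopent-4-enal, via lithium azaenolate 13 (not isolated), via alkylated imine 14 (not isolated)
Conditions: LiN(iPr)2, THF, −78 → 0 °C; 12, −78 °C → rt; aqueous oxalic acid, rt
Reagents that add atoms: water, O
Why: Metalloenamine alkylation with the reactive allylic bromide (SN2 and SN2′ give the same product), then imine hydrolysis; the alkenyl bromide is inert.

Step 5
Reactants: 15 4-bromopent-4-enal
Product: 16 2,5,5-tribromopent-1-ene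
Conditions: (PhO)3P, Br2, CH2Cl2, −60 °C → rt
Reagents that add atoms: bromine, BrBr
Why: Deoxygenative geminal dibromination of an aldehyde by the triphenyl phosphite–bromine adduct; no stereocentre is involved.

Step 6
Reactants: 10 (3aS,7aS)-4,4,7a-trimethyloctahydro-1H-inden-1-one; 16 2,5,5-tribromopent-1-ene
Product: 21 (1R,4aS,8aS)-1-(4-bromopent-4-en-1-yl)-5,5,8a-trimethyloctahydronaphthalen-2(1H)-one, via tribromopentenyllithium 17 (not isolated), via alkoxide adduct 18 (not isolated), via oxido carbenoid 19 (not isolated), via lithium enolate 20 (not isolated)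
Conditions: 16, LiN(iPr)2, THF–Et2O, −100 °C; add 10, −100 → −78 °C; n-BuLi, −100 → −40 °C; AcOH; then K2CO3, MeOH, rt
Reagents that add atoms: none
Why: Nozaki–Yamamoto β-oxido carbenoid homologation (a semipinacol-type 1,2-shift): after Br/Li exchange the more substituted ring carbon C10 migrates with retention to the carbenoid carbon as bromide leaves, enlarging the cyclopentanone to the ring B cyclohexanone and forming C9–C10 and enolate 20 regiospecifically; protonation anti to the angular methyl, secured by base equilibration, puts the side chain equatorial (1R, labdane 9S).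

Step 7
Reactants: 21 (1R,4aS,8aS)-1-(4-bromopent-4-en-1-yl)-5,5,8a-trimethyloctahydronaphthalen-2(1H)-one
Product: 23 (1R,4aS,8aS)-1-(4-bromopent-4-en-1-yl)-5,5,8a-trimethyl-1,4,4a,5,6,7,8,8a-octahydronaphthalen-2-yl trifluoromethanesulfonate, via potassium enolate 22 (not isolated)
Conditions: KN(SiMe3)2, THF, −78 °C; PhNTf2, −78 → 0 °C
Reagents that add atoms: N-phenylbis(trifluoromethanesulfonimide), O=S(=O)(N(c1ccccc1)S(=O)(=O)C(F)(F)F)C(F)(F)F
Why: Kinetic deprotonation takes the unhindered C7 methylene and not the C9 methine next to the quaternary C10, and O-triflation fixes the Δ7 enol triflate; C9 is untouched.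

Step 8
Reactants: 23 (1R,4aS,8aS)-1-(4-bromopent-4-en-1-yl)-5,5,8a-trimethyl-1,4,4a,5,6,7,8,8a-octahydronaphthalen-2-yl trifluoromethanesulfonate
Product: 24 (1S,4aS,8aS)-1-(4-bromopent-4-en-1-yl)-2,5,5,8a-tetramethyl-1,4,4a,5,6,7,8,8a-octahydronaphthalene
Conditions: Me2CuLi (from CuI and MeLi, 3 equiv), THF, −20 → 0 °C
Reagents that add atoms: lithium dimethylcuprate Me2CuLi, [Li+].C[Cu-]C
Why: Cuprate coupling of an enol triflate installs the C8 methyl on the Δ7 alkene; the unactivated 2-bromo-1-alkene is expected to react more slowly at this temperature.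

Step 9
Reactants: 24 (1S,4aS,8aS)-1-(4-bromopent-4-en-1-yl)-2,5,5,8a-tetramethyl-1,4,4a,5,6,7,8,8a-octahydronaphthalene; 25 2-oxoethyl acetate
Product: 28 (2S)-3-methylidene-5-[(1S,4aS,8aS)-2,5,5,8a-tetramethyl-1,4,4a,5,6,7,8,8a-octahydronaphthalen-1-yl]pentane-1,2-diyl diacetate, via alkenylchromium 26 (not isolated), via chromium alkoxide 27 (not isolated)
Conditions: CrCl2 (3 equiv), NiCl2 (2 mol %), chiral oxazoline–sulfonamide ligand (enantiomer giving Si-face addition), Et3N, THF, rt; then Ac2O, pyridine, DMAP, rt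
Reagents that add atoms: acetic anhydride, CC(=O)OC(C)=O
Why: Nozaki–Hiyama–Kishi coupling is aldehyde-selective and tolerates the ring alkene, the sulfonamide-ligated chromium delivers the alkenyl group to the Si face of the aldehyde (sets 14S), and acetylation of the alkoxide completes the diacetate; any minor 14R epimer is removed by preparative HPLC.

**Compound list**

1 | 1-chloro-3-methylbut-2-ene (prenyl chloride) | CC(C)=CCCl | starting material
2 | chloro(3-methylbut-2-en-1-yl)magnesium (prenylmagnesium chloride) | CC(C)=CC[Mg]Cl | intermediate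
3 | trimethyl(3-methylbut-2-en-1-yl)silane | CC(C)=CC[Si](C)(C)C | intermediate
4 | 2-methylcyclopent-2-en-1-one | CC1=CCCC1=O | starting material
5 | 3-iodoprop-1-ene (allyl iodide) | C=CCI | starting material
6 | trimethyl{[(3S)-2-methyl-3-(2-methylbut-3-en-2-yl)cyclopent-1-en-1-yl]oxy}silane | CC1=C(O[Si](C)(C)C)CC[C@H]1C(C)(C)C=C | intermediate
7 | lithium (3S)-2-methyl-3-(2-methylbut-3-en-2-yl)cyclopent-1-en-1-olate | [Li+].CC1=C([O-])CC[C@H]1C(C)(C)C=C | intermediate
8 | (2S,3S)-2-methyl-3-(2-methylbut-3-en-2-yl)-2-(prop-2-en-1-yl)cyclopentan-1-one | O=C1CC[C@@H](C(C)(C)C=C)[C@]1(C)CC=C | intermediate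
9 | (3aS,7aS)-4,4,7a-trimethyl-2,3,3a,4,7,7a-hexahydro-1H-inden-1-one | O=C1CC[C@H]2C(C)(C)C=CC[C@]12C | intermediate
10 | (3aS,7aS)-4,4,7a-trimethyloctahydro-1H-inden-1-one | O=C1CC[C@H]2C(C)(C)CCC[C@]12C | intermediate
11 | (E)-N-tert-butylethanimine | C/C=N/C(C)(C)C | starting material
12 | 2,3-dibromoprop-1-ene | C=C(Br)CBr | starting material
13 | lithium N-tert-butylethenamide | [Li+].C=C[N-]C(C)(C)C | intermediate
14 | (E)-4-bromo-N-tert-butylpent-4-en-1-imine | C=C(Br)CC/C=N/C(C)(C)C | intermediate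
15 | 4-bromopent-4-enal | C=C(Br)CCC=O | intermediate
16 | 2,5,5-tribromopent-1-ene | C=C(Br)CCC(Br)Br | intermediate
17 | (1,1,4-tribromopent-4-en-1-yl)lithium | [Li]C(Br)(Br)CCC(Br)=C | intermediate
18 | lithium (3aS,7aS)-4,4,7a-trimethyl-1-(1,1,4-tribromopent-4-en-1-yl)octahydro-1H-inden-1-olate (C1 epimers) | [Li+].[O-]C1(C(Br)(Br)CCC(Br)=C)CC[C@H]2C(C)(C)CCC[C@]12C | intermediate
19 | lithium (3aS,7aS)-1-(1,4-dibromo-1-lithiopent-4-en-1-yl)-4,4,7a-trimethyloctahydro-1H-inden-1-olate (epimers) | [Li+].[O-]C1(C([Li])(Br)CCC(Br)=C)CC[C@H]2C(C)(C)CCC[C@]12C | intermediate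
20 | lithium (4aS,8aS)-1-(4-bromopent-4-en-1-yl)-5,5,8a-trimethyl-3,4,4a,5,6,7,8,8a-octahydronaphthalen-2-olate | [Li+].C=C(Br)CCC1=C([O-])CC[C@H]2C(C)(C)CCC[C@]12C | intermediate
21 | (1R,4aS,8aS)-1-(4-bromopent-4-en-1-yl)-5,5,8a-trimethyloctahydronaphthalen-2(1H)-one | C=C(Br)CC[C@H]1C(=O)CC[C@H]2C(C)(C)CCC[C@]12C | intermediate
22 | potassium (1R,4aS,8aS)-1-(4-bromopent-4-en-1-yl)-5,5,8a-trimethyl-1,4,4a,5,6,7,8,8a-octahydronaphthalen-2-olate | [K+].C=C(Br)CC[C@H]1C([O-])=CC[C@H]2C(C)(C)CCC[C@]12C | intermediate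
23 | (1R,4aS,8aS)-1-(4-bromopent-4-en-1-yl)-5,5,8a-trimethyl-1,4,4a,5,6,7,8,8a-octahydronaphthalen-2-yl trifluoromethanesulfonate | C=C(Br)CC[C@H]1C(OS(=O)(=O)C(F)(F)F)=CC[C@H]2C(C)(C)CCC[C@]12C | intermediate
24 | (1S,4aS,8aS)-1-(4-bromopent-4-en-1-yl)-2,5,5,8a-tetramethyl-1,4,4a,5,6,7,8,8a-octahydronaphthalene | C=C(Br)CC[C@H]1C(C)=CC[C@H]2C(C)(C)CCC[C@]12C | intermediate
25 | 2-oxoethyl acetate (acetoxyacetaldehyde) | CC(=O)OCC=O | starting material
26 | dichloro{5-[(1S,4aS,8aS)-2,5,5,8a-tetramethyl-1,4,4a,5,6,7,8,8a-octahydronaphthalen-1-yl]pent-1-en-2-yl}chromium | C=C([Cr](Cl)Cl)CC[C@H]1C(C)=CC[C@H]2C(C)(C)CCC[C@]12C | intermediate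
27 | dichlorochromium alkoxide of (2S)-2-hydroxy-3-methylidene-5-[(1S,4aS,8aS)-2,5,5,8a-tetramethyl-1,4,4a,5,6,7,8,8a-octahydronaphthalen-1-yl]pentyl acetate | C=C(CC[C@H]1C(C)=CC[C@H]2C(C)(C)CCC[C@]12C)[C@H](O[Cr](Cl)Cl)COC(C)=O | intermediate
28 | (2S)-3-methylidene-5-[(1S,4aS,8aS)-2,5,5,8a-tetramethyl-1,4,4a,5,6,7,8,8a-octahydronaphthalen-1-yl]pentane-1,2-diyl diacetate | C=C(CC[C@H]1C(C)=CC[C@H]2C(C)(C)CCC[C@]12C)[C@@H](COC(C)=O)OC(C)=O | target

**Step count and risk**

Total step count: 9. Longest linear sequence: 7 (steps 1, 2, 3, 6, 7, 8, 9); the side-chain branch (steps 4 and 5) joins at step 6.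

Three steps most likely to fail:

Step 2 (the proposed new conjugate prenylation; risks are low turnover on the α-methyl enone and insufficient enantioselectivity). The fallback uses known chemistry, sets out from Grignard 2 and allyl iodide 5, and comes back at 8. Commercial 2-methylcyclopentane-1,3-dione is O-ethylated (EtOH, TsOH, benzene, water removal) to 3-ethoxy-2-methylcyclopent-2-en-1-one F1. Grignard 2 adds to its carbonyl through the γ-carbon to give 3-ethoxy-2-methyl-1-(2-methylbut-3-en-2-yl)cyclopent-2-en-1-ol F2, and dilute HCl (Stork–Danheiser transposition) gives 2-methyl-3-(2-methylbut-3-en-2-yl)cyclopent-2-en-1-one F3. Li/NH3 reduction and trapping of the regiodefined enolate with 5 gives racemic trans-2-methyl-3-(2-methylbut-3-en-2-yl)-2-(prop-2-en-1-yl)cyclopentan-1-one F4. Preparative chromatography on a chiral stationary phase then delivers 8, at the cost of half the material.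

Step 6 (carbenoid ring expansion; risks are slow addition of the hindered carbenoid 17 to the α-quaternary ketone, loss of the alkenyl bromide to n-BuLi, and migration of the methylene in place of C10). The fallback sets out from aldehyde 15 and ketone 10 and comes back at 21. Aldehyde 15 with PhSeH and ZnCl2 gives (4-bromopent-4-ene-1,1-diyl)bis(phenylselane) F5. n-BuLi at −78 °C cleaves one C–Se bond to [4-bromo-1-(phenylselanyl)pent-4-en-1-yl]lithium F6, a smaller and more nucleophilic reagent, which adds to 10 to give (3aS,7aS)-1-[4-bromo-1-(phenylselanyl)pent-4-en-1-yl]-4,4,7a-trimethyloctahydro-1H-inden-1-ol F7. AgBF4 on alumina in CH2Cl2 then triggers the selenium-based ring expansion, again with migration of the more substituted carbon, and base equilibration gives 21.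

Step 8 (methyl coupling; risk is competing reaction of the side-chain alkenyl bromide or sluggish coupling of the hindered triflate). The fallback sets out from ketone 21, bypasses 23, and comes back at 24. MeMgBr with CeCl3 in THF at −78 °C gives (1R,4aS,8aS)-1-(4-bromopent-4-en-1-yl)-2,5,5,8a-tetramethyldecahydronaphthalen-2-ol F8. Dehydration with SOCl2 and pyridine at −20 °C gives the Δ7 alkene 24 together with the exocyclic isomer, which is removed on AgNO3-impregnated silica.

**Further compounds**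

F1 | step 2 | 3-ethoxy-2-methylcyclopent-2-en-1-one | CCOC1=C(C)C(=O)CC1
F2 | step 2 | 3-ethoxy-2-methyl-1-(2-methylbut-3-en-2-yl)cyclopent-2-en-1-ol (racemic) | CCOC1=C(C)C(O)(C(C)(C)C=C)CC1
F3 | step 2 | 2-methyl-3-(2-methylbut-3-en-2-yl)cyclopent-2-en-1-one | CC1=C(C(C)(C)C=C)CCC1=O
F4 | step 2 | racemic trans-2-methyl-3-(2-methylbut-3-en-2-yl)-2-(prop-2-en-1-yl)cyclopentan-1-one | O=C1CC[C@@H](C(C)(C)C=C)[C@]1(C)CC=C.O=C1CC[C@H](C(C)(C)C=C)[C@@]1(C)CC=C
F5 | step 6 | (4-bromopent-4-ene-1,1-diyl)bis(phenylselane) | C=C(Br)CCC([Se]c1ccccc1)[Se]c1ccccc1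
F6 | step 6 | [4-bromo-1-(phenylselanyl)pent-4-en-1-yl]lithium | [Li]C(CCC(Br)=C)[Se]c1ccccc1
F7 | step 6 | (3aS,7aS)-1-[4-bromo-1-(phenylselanyl)pent-4-en-1-yl]-4,4,7a-trimethyloctahydro-1H-inden-1-ol (epimers) | OC1(C(CCC(Br)=C)[Se]c2ccccc2)CC[C@H]2C(C)(C)CCC[C@]12C
F8 | step 8 | (1R,4aS,8aS)-1-(4-bromopent-4-en-1-yl)-2,5,5,8a-tetramethyldecahydronaphthalen-2-ol (C2 epimers) | C=C(Br)CC[C@H]1C(C)(O)CC[C@H]2C(C)(C)CCC[C@]12C
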